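**Retrosynthetic overview**
1. Feature: the eleven-membered carbocycle is numbered C1 (acetoxy carbon), C2=C3(Me), C4 (aroyloxy carbon), C5, C6=C7(Me), C8–C10, C11 (gem-dimethyl). Its unit O–C1–C2=C3(Me)–C4–O is a Z-trisubstituted ene-1,4-diol. One silicon atom placed between the two oxygens makes it a seven-membered 1,3-dioxa-2-silacyclohept-5-ene, which can hold only the Z alkene.
2. Disconnections: the C4–O aroyl and C1–O acetyl esters; the two auxiliary sulfones on C9; C8–C9 by intramolecular π-allylpalladium alkylation; the Si–O tether; C2=C3 by silicon-tethered ring-closing metathesis.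
3. Halves: C9–C11/C1/C2 comes from isobutyraldehyde, 1,1-bis(phenylsulfonyl)ethene and vinyl Grignard, with C1 set by kinetic resolution. C3–C8 comes from two molecules of methacrolein and an allylborane, with C4 set by allylboration and C6=C7 by cross metathesis.
4. Ring order: the seven-membered silacycle is formed in step 9 and opened in step 10, because its two side chains are trans. The eleven-membered carbocycle is closed in step 12. The arene is bought.

Key step: step 9

Assumption: 2 and (+)-Ipc2B(allyl) are taken as purchasable, and the atom labels C1–C11 of the overview are used for every intermediate.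

Step 1
Reactants: 1 isobutyraldehyde; 2 1,1-bis(phenylsulfonyl)ethene
Product: 3 2,2-dimethyl-4,4-bis(phenylsulfonyl)butanal
Conditions: 1 (3 equiv), pyrrolidine (20 mol %), PhCO2H (20 mol %), CH2Cl2, 0 °C to rt
Reagents that add atoms: none
Why: Enamine-catalysed Michael addition, in which the pyrrolidine enamine of 1 attacks the free CH2 terminus of the doubly activated vinylidene bis-sulfone, forming C10–C11 and the quaternary C11, and the adduct has no α-hydrogen left and so cannot react again through its aldehyde.

Step 2
Reactants: 3 2,2-dimethyl-4,4-bis(phenylsulfonyl)butanal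
Product: 4 rac-4,4-dimethyl-6,6-bis(phenylsulfonyl)hex-1-en-3-ol
Conditions: CH2=CHMgBr (2.3 equiv), THF, −78 to 0 °C; aq NH4Cl
Reagents that add atoms: vinylmagnesium bromide, C=C[Mg]Br
Why: Grignard 1,2-addition to a non-enolisable aldehyde, in which the first equivalent is spent on the acidic C9–H (its stabilised magnesium carbanion could reach the carbonyl only through a four-membered ring and stays idle), the second forms C1–C2, and C1 is deliberately made racemic for resolution in step 3.

Step 3
Reactants: 4 rac-4,4-dimethyl-6,6-bis(phenylsulfonyl)hex-1-en-3-ol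
Product: 5 (3S)-4,4-dimethyl-6,6-bis(phenylsulfonyl)hex-1-en-3-ol
Conditions: Ti(OiPr)4 (0.5 equiv), L-(+)-DIPT (0.6 equiv), tBuOOH (0.6 equiv), 4 Å MS, CH2Cl2, −20 °C, taken past half conversion
Reagents that add atoms: none
Why: Sharpless kinetic resolution, in which L-(+)-DIPT should epoxidise the (R)-carbinol much faster (to the anti epoxy alcohol), so that the slow (S)-enantiomer is recovered enantiopure and fixes C1; it is spatially the enantiomer left over from simple 1-alken-3-ols, and its descriptor is reversed only because C11 outranks vinyl.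

Step 4
Reactants: 6 methacrolein
Product: 8 (3R)-2-methylhexa-1,5-dien-3-ol, via diisopinocampheylborinate 7 (not isolated)
Conditions: (+)-Ipc2B(allyl) (from (−)-α-pinene, 1.1 equiv), Et2O, −78 °C; then 3 M NaOH, 30% H2O2, 0 °C to rt
Reagents that add atoms: (+)-B-allyldiisopinocampheylborane, C=CCB([C@H]1C[C@H]2C[C@@H]([C@@H]1C)C2(C)C)[C@H]1C[C@H]2C[C@@H]([C@@H]1C)C2(C)C
Why: Brown allylboration through a closed chair six-membered transition state, in which the isopinocampheyl groups derived from (−)-α-pinene steer the allyl group to the Re face of the aldehyde and set C4 as R, while the cyclic 1,2-mode leaves the conjugated alkene untouched.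

Step 5
Reactants: 8 (3R)-2-methylhexa-1,5-dien-3-ol; 6 methacrolein
Product: 9 (2E,5R)-5-hydroxy-2,6-dimethylhepta-2,6-dienal
Conditions: 6 (5 equiv), second-generation Grubbs catalyst RuCl2(=CHPh)(SIMes)(PCy3) (5 mol %), CH2Cl2, 40 °C
Reagents that add atoms: none
Why: Olefin cross metathesis between the reactive monosubstituted C6 alkene and the electron-poor, non-homodimerising methacrolein, which forms C6=C7 under thermodynamic control as the E enal, while the hindered isopropenyl group next to the carbinol stays out and no small ring is available to the 1,5-diene.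

Step 6
Reactants: 9 (2E,5R)-5-hydroxy-2,6-dimethylhepta-2,6-dienal
Product: 10 (2E,5R)-2,6-dimethylhepta-2,6-diene-1,5-diol
Conditions: NaBH4, CeCl3·7H2O, MeOH, −20 to 0 °C
Reagents that add atoms: none
Why: Luche reduction delivers hydride only to the carbonyl carbon of the enal, so C8 becomes the primary allylic alcohol with the E alkene and C4 unchanged.

Step 7
Reactants: 10 (2E,5R)-2,6-dimethylhepta-2,6-diene-1,5-diol
Product: 11 (2E,5R)-5-hydroxy-2,6-dimethylhepta-2,6-dien-1-yl methyl carbonate
Conditions: ClCO2Me (1.05 equiv), pyridine, CH2Cl2, −78 to −20 °C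
Reagents that add atoms: methyl chloroformate, COC(=O)Cl
Why: Chemoselective O-acylation, in which the unhindered primary allylic hydroxyl at C8 should be acylated well before the secondary C4 hydroxyl flanked by the isopropenyl group, so no protecting group is needed in this half.

Step 8
Reactants: 5 (3S)-4,4-dimethyl-6,6-bis(phenylsulfonyl)hex-1-en-3-ol; 12 dichlorodiisopropylsilane; 11 (2E,5R)-5-hydroxy-2,6-dimethylhepta-2,6-dien-1-yl methyl carbonate
Product: 14 diisopropylsilylene bis-ether of 5 and 11 (metathesis precursor), via chlorosilyl ether 13 (not isolated)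
Conditions: 12 (3 equiv), imidazole, CH2Cl2, 0 °C to rt; filter under argon, strip excess 12 in vacuo; then 11, imidazole, DMAP (cat), DMF, rt to 40 °C
Reagents that add atoms: none
Why: Two successive nucleophilic substitutions at silicon (silyl ether formation), in which the neopentylic carbinol 5 meets an excess of 12 and stops at the monochloride, the less hindered 11 then displaces the remaining chloride, and only O–H bonds are broken so C1 and C4 keep their configurations.

Step 9
Reactants: 14 diisopropylsilylene bis-ether of 5 and 11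
Product: 15 (4R,7S)-2,2-diisopropyl-5-methyl-1,3-dioxa-2-silacyclohept-5-ene carrying the carbonate chain on ring C4 (route C4) and the bis-sulfone chain on ring C7 (route C1)
Conditions: second-generation Grubbs catalyst RuCl2(=CHPh)(SIMes)(PCy3) (10 mol % in two portions), 1,4-benzoquinone (10 mol %), toluene (5 mM), 80 to 110 °C, argon sparge
Reagents that add atoms: none
Why: Olefin metathesis by the metallacyclobutane mechanism: the benzylidene first exchanges with the monosubstituted vinyl group on C1, the resulting C2 alkylidene adds [2+2] across the tethered isopropenyl π-bond at C3, and cycloreversion gives C2=C3 together with Ru=CH2, which carries the chain while ethene is swept out. The closest known reaction type is temporary silicon-tethered ring-closing metathesis of bis(allyloxy)silanes to seven-membered silaketals, including cases that give trisubstituted alkenes. The single ring formed is the seven-membered dioxasilacycloheptene, closed by intramolecular alkylidene–alkene metathesis with the new alkene endocyclic, and a ring of this size cannot hold an E alkene, so C1 and C4 must end cis on C2=C3 (Z). No stereocentre is created, C1 (S) and C4 (R) are spectators, and their side chains end trans on the silacycle. The step needs site selectivity against C6=C7 and against dimerisation, which the substrate secures because C6=C7 is trisubstituted and would demand an eight-membered ring, the carbonate and sulfones do not bind ruthenium, and the tether at high dilution makes the isopropenyl group the nearest partner. The isopropyl groups shield silicon, so the silaketal should survive hot toluene and chromatography.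

Step 10
Reactants: 15 silacycle
Product: 16 (2E,5R,6Z,8S)-5,8-dihydroxy-2,6,9,9-tetramethyl-11,11-bis(phenylsulfonyl)undeca-2,6-dien-1-yl methyl carbonate
Conditions: HF·pyridine, pyridine, THF, 0 °C to rt
Reagents that add atoms: none
Why: Fluoride-driven Si–O cleavage under buffered, non-basic conditions spares the methyl carbonate and the acidic C9–H and avoids acid-promoted dihydrofuran formation, and the tether has to go now because trans side chains on a seven-membered ring could not be bridged by the C8–C9 bond.

Step 11
Reactants: 16 Z-enediol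
Product: 17 (2E,5R,6Z,8S)-5-(tert-butyldimethylsilyloxy)-8-hydroxy-2,6,9,9-tetramethyl-11,11-bis(phenylsulfonyl)undeca-2,6-dien-1-yl methyl carbonate
Conditions: TBSCl (1.15 equiv), imidazole, DMF, 0 °C to rt
Reagents that add atoms: tert-butyldimethylsilyl chloride, CC(C)(C)[Si](C)(C)Cl
Why: Site-selective silylation, in which the C4 hydroxyl reacts while the neopentylic C1 hydroxyl next to C11 should be inert to TBSCl/imidazole; this masks the one oxygen that could reach the π-allyl terminus C8 through a six-membered ring and differentiates the two oxygens for the endgame.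

Step 12
Reactants: 17 mono-silyl ether
Product: 18 (1S,2Z,4R,6E)-4-(tert-butyldimethylsilyloxy)-3,7,11,11-tetramethyl-9,9-bis(phenylsulfonyl)cycloundeca-2,6-dien-1-ol
Conditions: Pd(PPh3)4 (10 mol %), dppe (10 mol %), THF, 65 °C, 17 added by syringe pump (final 2 mM)
Reagents that add atoms: none
Why: Intramolecular Tsuji–Trost allylic alkylation under neutral conditions, in which zerovalent palladium ionises only the primary allylic carbonate (allylic alcohols and silyl ethers are not leaving groups), loss of CO2 frees methoxide that deprotonates C9–H, and the soft bis-sulfonyl carbanion attacks the less hindered C8 end of the syn π-allyl with the E geometry retained, helped by the Z-enediol turn, the gem-dimethyl group and high dilution.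

Step 13
Reactants: 18 macrocyclic bis-sulfone
Product: 19 (1S,2Z,4R,6E)-4-(tert-butyldimethylsilyloxy)-3,7,11,11-tetramethylcycloundeca-2,6-dien-1-ol
Conditions: Mg turnings (30 equiv), MeOH–THF 4:1, rt to 50 °C; aq NH4Cl
Reagents that add atoms: none
Why: Reductive desulfonylation by electron transfer from magnesium in methanol cleaves both C9–S bonds in turn to sulfinate and a carbanion that methanol protonates, and isolated alkenes, the silyl ether and the free alcohol are not reducible under these conditions, which is why both esters are installed only afterwards.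

Step 14
Reactants: 19 macrocyclic alcohol
Product: 20 (1S,2Z,4R,6E)-4-(tert-butyldimethylsilyloxy)-3,7,11,11-tetramethylcycloundeca-2,6-dien-1-yl acetate
Conditions: Ac2O (5 equiv), Et3N, DMAP (0.3 equiv), CH2Cl2, rt
Reagents that add atoms: acetic anhydride, CC(=O)OC(C)=O
Why: DMAP-catalysed acylation is strong enough for the hindered neopentylic C1 hydroxyl, which is the only free hydroxyl present, and it proceeds at oxygen with retention at C1.

Step 15
Reactants: 20 silyl ether acetate
Product: 21 (1S,2Z,4R,6E)-4-hydroxy-3,7,11,11-tetramethylcycloundeca-2,6-dien-1-yl acetate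
Conditions: HF·pyridine, pyridine, THF, 0 °C to rt
Reagents that add atoms: none
Why: Fluoride desilylation in a weakly acidic medium frees the C4 hydroxyl without generating an alkoxide, so the acetyl group should not migrate from the C1 oxygen to the C4 oxygen.

Step 16
Reactants: 22 4-hydroxybenzoic acid
Product: 24 4-(tert-butyldimethylsilyloxy)benzoic acid, via bis-silylated benzoate 23 (not isolated)
Conditions: TBSCl (2.4 equiv), imidazole (5 equiv), DMF, rt; then AcOH–THF–H2O 3:1:1, rt
Reagents that add atoms: tert-butyldimethylsilyl chloride, CC(C)(C)[Si](C)(C)Cl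
Why: Exhaustive silylation followed by selective solvolysis works because the silyl ester is far more labile than the aryl silyl ether, so mild aqueous acid returns the free acid with the phenol still masked.

Step 17
Reactants: 21 hydroxy acetate; 24 4-(tert-butyldimethylsilyloxy)benzoic acid
Product: 25 (1R,2Z,4S,7E)-4-acetoxy-2,5,5,8-tetramethylcycloundeca-2,7-dien-1-yl 4-(tert-butyldimethylsilyloxy)benzoate, that is the acetate at route C1 (S) and the silylated aroyl ester at route C4 (R)
Conditions: DCC (1.5 equiv), DMAP (0.5 equiv), CH2Cl2, 0 °C to rt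
Reagents that add atoms: none
Why: Steglich esterification acylates the only free hydroxyl through the acylpyridinium ion, the C4–O bond is not broken so C4 stays R, and the masked phenol cannot compete or oligomerise.

Step 18
Reactants: 25 silyl-protected diester
Product: 26 target CNP0246761.2, the (route C1 S, C2 Z, C4 R, C6 E) 1-acetoxy-3,7,11,11-tetramethylcycloundeca-2,6-dien-4-yl 4-hydroxybenzoate
Conditions: Bu4NF (1.1 equiv), AcOH (1.1 equiv), THF, 0 °C
Reagents that add atoms: none
Why: Buffered fluoride desilylation cleaves the aryl silyl ether quickly because phenoxide is a good leaving group from silicon, and acetic acid keeps the medium too weakly basic to touch the acetate or the benzoate.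

**Compound list**
1 | isobutyraldehyde | CC(C)C=O | starting material
2 | 1,1-bis(phenylsulfonyl)ethene | C=C(S(=O)(=O)c1ccccc1)S(=O)(=O)c1ccccc1 | starting material
3 | 2,2-dimethyl-4,4-bis(phenylsulfonyl)butanal | O=CC(C)(C)CC(S(=O)(=O)c1ccccc1)S(=O)(=O)c1ccccc1 | intermediate
4 | rac-4,4-dimethyl-6,6-bis(phenylsulfonyl)hex-1-en-3-ol | C=CC(O)C(C)(C)CC(S(=O)(=O)c1ccccc1)S(=O)(=O)c1ccccc1 | intermediate
5 | (3S)-4,4-dimethyl-6,6-bis(phenylsulfonyl)hex-1-en-3-ol | O[C@H](C(C)(C)CC(S(=O)(=O)c1ccccc1)S(=O)(=O)c1ccccc1)C=C | intermediate
6 | methacrolein | CC(=C)C=O | starting material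
7 | (3R)-2-methylhexa-1,5-dien-3-yl diisopinocampheylborinate | B(O[C@H](CC=C)C(C)=C)([C@H]1C[C@H]2C[C@@H]([C@@H]1C)C2(C)C)[C@H]1C[C@H]2C[C@@H]([C@@H]1C)C2(C)C | intermediate
8 | (3R)-2-methylhexa-1,5-dien-3-ol | O[C@H](CC=C)C(C)=C | intermediate
9 | (2E,5R)-5-hydroxy-2,6-dimethylhepta-2,6-dienal | O[C@H](C/C=C(\C)C=O)C(C)=C | intermediate
10 | (2E,5R)-2,6-dimethylhepta-2,6-diene-1,5-diol | O[C@H](C/C=C(\C)CO)C(C)=C | intermediate
11 | (2E,5R)-5-hydroxy-2,6-dimethylhepta-2,6-dien-1-yl methyl carbonate | O[C@H](C/C=C(\C)COC(=O)OC)C(C)=C | intermediate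
12 | dichlorodiisopropylsilane | CC(C)[Si](Cl)(Cl)C(C)C | starting material
13 | chlorodiisopropylsilyl ether of 5 | CC(C)[Si](Cl)(C(C)C)O[C@H](C(C)(C)CC(S(=O)(=O)c1ccccc1)S(=O)(=O)c1ccccc1)C=C | intermediate
14 | diisopropylsilylene bis-ether of 5 (C1, S) and 11 (C4, R) | CC(C)[Si](C(C)C)(O[C@H](C(C)(C)CC(S(=O)(=O)c1ccccc1)S(=O)(=O)c1ccccc1)C=C)O[C@H](C/C=C(\C)COC(=O)OC)C(C)=C | intermediate
15 | (4R,7S)-2,2-diisopropyl-5-methyl-1,3-dioxa-2-silacyclohept-5-ene with both side chains | CC(C)[Si]1(C(C)C)O[C@H](C(C)(C)CC(S(=O)(=O)c2ccccc2)S(=O)(=O)c2ccccc2)C=C(C)[C@@H](C/C=C(\C)COC(=O)OC)O1 | intermediate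
16 | (2E,5R,6Z,8S)-5,8-dihydroxy-2,6,9,9-tetramethyl-11,11-bis(phenylsulfonyl)undeca-2,6-dien-1-yl methyl carbonate | O[C@H](C(C)(C)CC(S(=O)(=O)c1ccccc1)S(=O)(=O)c1ccccc1)/C=C(/C)[C@H](O)C/C=C(\C)COC(=O)OC | intermediate
17 | C4 tert-butyldimethylsilyl ether of 16 | O[C@H](C(C)(C)CC(S(=O)(=O)c1ccccc1)S(=O)(=O)c1ccccc1)/C=C(/C)[C@H](O[Si](C)(C)C(C)(C)C)C/C=C(\C)COC(=O)OC | intermediate
18 | (1S,2Z,4R,6E)-4-(tert-butyldimethylsilyloxy)-3,7,11,11-tetramethyl-9,9-bis(phenylsulfonyl)cycloundeca-2,6-dien-1-ol | O[C@H]1/C=C(/C)[C@H](O[Si](C)(C)C(C)(C)C)C/C=C(\C)CC(S(=O)(=O)c2ccccc2)(S(=O)(=O)c2ccccc2)CC1(C)C | intermediate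
19 | (1S,2Z,4R,6E)-4-(tert-butyldimethylsilyloxy)-3,7,11,11-tetramethylcycloundeca-2,6-dien-1-ol | O[C@H]1/C=C(/C)[C@H](O[Si](C)(C)C(C)(C)C)C/C=C(\C)CCCC1(C)C | intermediate
20 | C1 acetate of 19 | CC(=O)O[C@H]1/C=C(/C)[C@H](O[Si](C)(C)C(C)(C)C)C/C=C(\C)CCCC1(C)C | intermediate
21 | (1S,2Z,4R,6E)-4-hydroxy-3,7,11,11-tetramethylcycloundeca-2,6-dien-1-yl acetate | CC(=O)O[C@H]1/C=C(/C)[C@H](O)C/C=C(\C)CCCC1(C)C | intermediate
22 | 4-hydroxybenzoic acid | OC(=O)c1ccc(O)cc1 | starting material
23 | tert-butyldimethylsilyl 4-(tert-butyldimethylsilyloxy)benzoate | CC(C)(C)[Si](C)(C)OC(=O)c1ccc(O[Si](C)(C)C(C)(C)C)cc1 | intermediate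
24 | 4-(tert-butyldimethylsilyloxy)benzoic acid | OC(=O)c1ccc(O[Si](C)(C)C(C)(C)C)cc1 | intermediate
25 | phenol-silylated target | CC(=O)O[C@H]1/C=C(/C)[C@H](OC(=O)c2ccc(O[Si](C)(C)C(C)(C)C)cc2)C/C=C(\C)CCCC1(C)C | intermediate
26 | CNP0246761.2 | CC(=O)O[C@H]1/C=C(/C)[C@H](OC(=O)c2ccc(O)cc2)C/C=C(\C)CCCC1(C)C | target

**Step count**
Total: 18 steps. Longest linear sequence: 14 steps (4, 5, 6, 7, 8, 9, 10, 11, 12, 13, 14, 15, 17, 18).

**Steps most likely to fail**

Step 9 (tethered metathesis).
- What may go wrong: ruthenium may load too slowly on the C1 vinyl group, which is screened by the quaternary C11 and the silyl ether. Catalyst decay, alkene migration and intermolecular coupling could then overtake closure onto the 1,1-disubstituted partner.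
- Fallback: relay ring-closing metathesis, setting out from 3 and coming back at 15. Hept-1-en-6-yne is hydrozirconated at the alkyne with Cp2Zr(H)Cl and transmetalated with Me2Zn to (E)-hepta-1,6-dienyl(methyl)zinc F1. After one extra equivalent of Me2Zn has taken the C9–H, this reagent adds to 3 to give the racemic relay dienol F2. Sharpless kinetic resolution with L-(+)-DIPT as in step 3, now on a more reactive disubstituted alkene, leaves the (S)-relay dienol F3. Compound 12 converts it into the relay chlorosilyl ether F4, and 11 then gives the relay silaketal F5. With the same catalyst, ruthenium enters at the unhindered terminal alkene, expels cyclopentene and is thereby delivered onto C2 intramolecularly. Closure onto the isopropenyl group then gives 15.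

Step 12 (eleven-membered ring closure).
- What may go wrong: intermolecular alkylation may lead to oligomers, attack at C6 would give a nine-membered ring, and syn–anti equilibration of a long-lived π-allyl may erode the E geometry.
- Fallback: metal-free SN2 ring closure, setting out from 17 and coming back at 18. K2CO3 in MeOH removes the methyl carbonate to give the primary allylic alcohol F6. MsCl, LiCl and 2,4,6-collidine in DMF at 0 °C convert only that unhindered hydroxyl into the primary allylic chloride F7 without allylic transposition. Slow addition of F7 to Cs2CO3 and catalytic Bu4NI in DMF (2 mM) lets the C9 carbanion displace chloride directly at C8. No π-allyl is formed, so neither C6 attack nor alkene isomerisation is open, and 18 results.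

Step 8 (mixed silaketal).
- What may go wrong: the second substitution at a silicon atom already carrying two isopropyl groups and a neopentylic alkoxide may be sluggish. Alkoxide exchange may also scramble the product into the two symmetrical silaketals.
- Fallback: a hydrosilane route, setting out from 5 and coming back at 14. Chlorodiisopropylsilane and imidazole give the isolable diisopropylsilyl (Si–H) ether F8, which can be purified free of any second electrophilic site. N-Bromosuccinimide in CH2Cl2 at 0 °C turns Si–H into the more reactive bromosilyl ether F9. Addition of 11, Et3N and DMAP then gives 14.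

**Further compounds**
F1 | step 9 | (E)-hepta-1,6-dienyl(methyl)zinc | C[Zn]/C=C/CCCC=C
F2 | step 9 | rac-(5E)-3,3-dimethyl-1,1-bis(phenylsulfonyl)undeca-5,10-dien-4-ol | OC(/C=C/CCCC=C)C(C)(C)CC(S(=O)(=O)c1ccccc1)S(=O)(=O)c1ccccc1
F3 | step 9 | (4S,5E)-3,3-dimethyl-1,1-bis(phenylsulfonyl)undeca-5,10-dien-4-ol | O[C@H](C(C)(C)CC(S(=O)(=O)c1ccccc1)S(=O)(=O)c1ccccc1)/C=C/CCCC=C
F4 | step 9 | chlorodiisopropylsilyl ether of F3 | CC(C)[Si](Cl)(C(C)C)O[C@H](C(C)(C)CC(S(=O)(=O)c1ccccc1)S(=O)(=O)c1ccccc1)/C=C/CCCC=C
F5 | step 9 | diisopropylsilylene bis-ether of F3 and 11 | CC(C)[Si](C(C)C)(O[C@H](C(C)(C)CC(S(=O)(=O)c1ccccc1)S(=O)(=O)c1ccccc1)/C=C/CCCC=C)O[C@H](C/C=C(\C)COC(=O)OC)C(C)=C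
F6 | step 12 | (2E,5R,6Z,8S)-5-(tert-butyldimethylsilyloxy)-2,6,9,9-tetramethyl-11,11-bis(phenylsulfonyl)undeca-2,6-diene-1,8-diol | O[C@H](C(C)(C)CC(S(=O)(=O)c1ccccc1)S(=O)(=O)c1ccccc1)/C=C(/C)[C@H](O[Si](C)(C)C(C)(C)C)C/C=C(\C)CO
F7 | step 12 | primary allylic chloride derived from F6 | O[C@H](C(C)(C)CC(S(=O)(=O)c1ccccc1)S(=O)(=O)c1ccccc1)/C=C(/C)[C@H](O[Si](C)(C)C(C)(C)C)C/C=C(\C)CCl
F8 | step 8 | diisopropylsilyl (Si–H) ether of 5 | CC(C)[SiH](C(C)C)O[C@H](C(C)(C)CC(S(=O)(=O)c1ccccc1)S(=O)(=O)c1ccccc1)C=C
F9 | step 8 | bromodiisopropylsilyl ether of 5 | CC(C)[Si](Br)(C(C)C)O[C@H](C(C)(C)CC(S(=O)(=O)c1ccccc1)S(=O)(=O)c1ccccc1)C=C
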